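**Plan**
- Retrosynthesis: the O–CH3 and O–Si groups are removed first. The six-membered ring is then cut at two bonds: (a) chain-bearing ring carbon to one oxygenated neighbour, and (b) its other oxygenated neighbour to the oxygenated carbon next to C–CH3. This gives a two-carbon 1-siloxyalkyne and a four-carbon diacyl unit.
- Enabling feature: the ring carbons C(=O)–C(O)=C(CH3)–C(=O) are a but-2-ene-1,4-dioyl (maleoyl) unit, the ring-opened form of the four-membered ring of 3-methoxy-4-methylcyclobutene-1,2-dione. Monovalent cobalt inserts into its strained C(=O)–C(=O) bond, and the diacyl cobaltacycle takes up the C≡C of the alkyne.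
- Chain: the C15=C16 alkene of a C20 ester is cut by Julia–Kocienski olefination (C15 aldehyde from pentadecanolide plus a pentyl sulfone). One-carbon homologation of the ester then gives the ynol silyl ether.
- Forward order: chain ester, then siloxyalkyne; separately dimethyl squarate, then methylcyclobutenedione, then cobaltacycle; the quinone ring forms in one step; hydrolysis ends the route.
- Stereochemistry: there is no stereocentre; the single E alkene is set in the Julia–Kocienski step and carried unchanged.

Key step: step 9

Remark on the chemistry: the 2,5-dihydroxy-1,4-benzoquinone core exchanges its two O–H protons between the two pairs of ring oxygens (degenerate tautomerism). The two ring carbons that are C=O in the key-step product therefore appear as the two C–OH carbons in the usual formula of 19; it is the same compound.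

Assumption: complex 5 is formulated as an octahedral trivalent cobalt diacyl complex with chloride, pyridine and neutral N,N-bound dimethylglyoxime; ClCo(PPh3)3 is taken as a purchased reagent. In the SMILES of the cobalt complexes the donor bonds from phosphorus and nitrogen are drawn as ordinary bonds with formal charges (donor atom positive, cobalt negative), each complex being neutral overall.

**Step 1**
Reactants: 1 dimethyl squarate (3,4-dimethoxycyclobut-3-ene-1,2-dione)
Product: 3 3-methoxy-4-methylcyclobut-3-ene-1,2-dione, via hydroxycyclobutenone adduct 2 (not isolated)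
Conditions: MeLi (1.05 equiv), THF, −78 °C; H2O quench, extraction; crude 2 in CH2Cl2, 12 M HCl (cat.), 0 °C → rt
Reagents that add atoms: methyllithium, [Li]C
Why: 1,2-addition of the organolithium to one carbonyl of the squarate ester stops at the mono-adduct at low temperature, and acid then ionises the tertiary allylic alcohol and hydrolyses the methoxy-stabilised cation with loss of methanol (organolithium addition to a squarate followed by acid-promoted 1,3-carbonyl transposition).

**Step 2**
Reactants: 3 3-methoxy-4-methylcyclobut-3-ene-1,2-dione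
Product: 5 chloro(dimethylglyoxime)(pyridine)(2-methoxy-3-methylbut-2-ene-1,4-dioyl)cobalt, via bis(triphenylphosphine) maleoylcobalt chloride 4 (not isolated)
Conditions: ClCo(PPh3)3 (1.05 equiv), benzene, rt, Ar; then dimethylglyoxime, pyridine, rt
Reagents that add atoms: chlorotris(triphenylphosphine)cobalt, Cl[Co-3]([P+](c1ccccc1)(c1ccccc1)c1ccccc1)([P+](c1ccccc1)(c1ccccc1)c1ccccc1)[P+](c1ccccc1)(c1ccccc1)c1ccccc1; dimethylglyoxime, CC(=NO)C(C)=NO; pyridine, c1ccncc1
Why: Oxidative addition of monovalent cobalt into the strained C(=O)–C(=O) bond gives the five-membered trivalent cobalt diacyl metallacycle, and substitution of the two phosphines by dimethylglyoxime and pyridine gives the air-stable complex that reacts with alkynes under Lewis acid activation (C–C bond insertion followed by ligand exchange).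

**Step 3**
Reactants: 6 1-phenyl-1H-tetrazole-5-thiol; 7 1-bromopentane
Product: 8 5-(pentylsulfanyl)-1-phenyl-1H-tetrazole
Conditions: K2CO3, acetone, reflux
Reagents that add atoms: none
Why: The soft thiolate displaces the primary bromide (SN2 S-alkylation).

**Step 4**
Reactants: 8 5-(pentylsulfanyl)-1-phenyl-1H-tetrazole
Product: 9 5-(pentylsulfonyl)-1-phenyl-1H-tetrazole
Conditions: 30% H2O2, (NH4)6Mo7O24·4H2O (cat.), EtOH, 0 °C → rt
Reagents that add atoms: hydrogen peroxide, OO
Why: Peroxide oxidation catalysed by ammonium heptamolybdate takes the sulfide through the sulfoxide to the sulfone without touching the tetrazole (sulfide to sulfone oxidation).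

**Step 5**
Reactants: 10 pentadecanolide (oxacyclohexadecan-2-one)
Product: 11 methyl 15-hydroxypentadecanoate
Conditions: MeOH, H2SO4 (cat.), reflux
Reagents that add atoms: methanol, CO
Why: Acid-catalysed transesterification in excess methanol opens the macrolactone to the hydroxy ester (Fischer-type methanolysis).

**Step 6**
Reactants: 11 methyl 15-hydroxypentadecanoate
Product: 12 methyl 15-oxopentadecanoate
Conditions: TEMPO (cat.), PhI(OAc)2, CH2Cl2, rt
Reagents that add atoms: none
Why: The oxoammonium salt formed from TEMPO oxidises the primary alcohol and stops at the aldehyde, and the ester is inert (TEMPO/hypervalent iodine oxidation).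

**Step 7**
Reactants: 12 methyl 15-oxopentadecanoate; 9 5-(pentylsulfonyl)-1-phenyl-1H-tetrazole
Product: 13 methyl (E)-icos-15-enoate
Conditions: 9, KN(SiMe3)2, DME, −60 °C; then 12, −60 °C → rt
Reagents that add atoms: none
Why: Julia–Kocienski olefination, in which the potassium sulfonyl carbanion adds to the unbranched aldehyde through an open transition state in DME, and Smiles rearrangement with antiperiplanar loss of SO2 and tetrazolate should then give the E alkene while the methyl ester survives at low temperature.

**Step 8**
Reactants: 13 methyl (E)-icos-15-enoate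
Product: 16 (E)-(henicos-16-en-1-yn-1-yloxy)tri(propan-2-yl)silane, via dibromomethyl ketone enolate 14 (not isolated), via lithium ynolate 15 (not isolated)
Conditions: CH2Br2, lithium 2,2,6,6-tetramethylpiperidide, THF, −78 °C; LiN(SiMe3)2; n-BuLi, −78 °C → rt; then i-Pr3SiCl, −78 °C → rt
Reagents that add atoms: dibromomethane, BrCBr; chlorotri(propan-2-yl)silane, CC(C)[Si](Cl)(C(C)C)C(C)C
Why: Kowalski ester homologation, in which dibromomethyllithium adds to the ester, bromine–lithium exchange on the dibromo enolate triggers a 1,2-shift of the chain to the lithium ynolate, and the bulky silyl chloride traps the ynolate on oxygen.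

**Step 9**
Reactants: 5 chloro(dimethylglyoxime)(pyridine)(2-methoxy-3-methylbut-2-ene-1,4-dioyl)cobalt; 16 (E)-(henicos-16-en-1-yn-1-yloxy)tri(propan-2-yl)silane
Product: 18 2-methoxy-3-methyl-6-[(E)-nonadec-14-en-1-yl]-5-[tri(propan-2-yl)silyloxy]cyclohexa-2,5-diene-1,4-dione, via seven-membered cobaltacycle 17 (not isolated)
Conditions: SnCl4 (0.5 equiv), 2,6-di-tert-butylpyridine, CH2Cl2, −40 °C → rt
Reagents that add atoms: none
Why: The Lewis acid should bind the acyl oxygen next to the methoxy-bearing carbon (five-membered chelate with the OCH3 oxygen), the electron-rich alkyne then inserts into that Co–acyl bond to give cobaltacycle 17, and C–C reductive elimination from trivalent cobalt joins the second acyl carbon to the oxygen-bearing alkyne carbon and releases monovalent cobalt. The closest known reaction type is the Lewis-acid-promoted annulation of maleoylcobalt dimethylglyoxime complexes with alkynes to 1,4-benzoquinones. The six-membered carbocycle closes as a formal [4+2] union: the five-membered metallacycle expands by the two alkyne carbons and then contracts with extrusion of cobalt. No stereocentre is formed, and the remote E alkene should not react because an unactivated alkene does not insert under these conditions. The step needs regioselectivity, and the polarity match should secure it: the nucleophilic chain-bearing alkyne carbon (β to oxygen) bonds to the more electrophilic acyl carbon, the one next to C–OCH3 that lies outside the vinylogous ester and is the carbonyl attacked by nucleophiles in 3-alkoxy-4-alkylcyclobutenediones, so the siloxy carbon bonds to the acyl carbon next to C–CH3 and the two oxygens end para with the chain para to methyl.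

**Step 10**
Reactants: 18 2-methoxy-3-methyl-6-[(E)-nonadec-14-en-1-yl]-5-[tri(propan-2-yl)silyloxy]cyclohexa-2,5-diene-1,4-dione
Product: 19 2,5-dihydroxy-3-methyl-6-[(E)-nonadec-14-en-1-yl]cyclohexa-2,5-diene-1,4-dione
Conditions: 2 M NaOH, EtOH/THF/H2O (degassed), 60 °C; then 2 M HCl, 0 °C
Reagents that add atoms: sodium hydroxide, [Na+].[OH-]
Why: Hydroxide cleaves the Si–O bond and replaces methoxide by addition–elimination at the vinylogous ester carbon, the quinone bis-enolate resists further attack, and acidification should give the dihydroxyquinone (vinylogous ester saponification and desilylation).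

**Compound list**
1 | dimethyl squarate (3,4-dimethoxycyclobut-3-ene-1,2-dione) | COC1=C(OC)C(=O)C1=O | starting material
2 | 4-hydroxy-2,3-dimethoxy-4-methylcyclobut-2-en-1-one (racemic; formed first as its lithium alkoxide) | COC1=C(OC)C(C)(O)C1=O | intermediate
3 | 3-methoxy-4-methylcyclobut-3-ene-1,2-dione | COC1=C(C)C(=O)C1=O | intermediate
4 | chlorobis(triphenylphosphine)(2-methoxy-3-methylbut-2-ene-1,4-dioyl)cobalt | COC1=C(C)C(=O)[Co-2](Cl)([P+](c2ccccc2)(c2ccccc2)c2ccccc2)([P+](c2ccccc2)(c2ccccc2)c2ccccc2)C1=O | intermediate
5 | chloro(dimethylglyoxime)(pyridine)(2-methoxy-3-methylbut-2-ene-1,4-dioyl)cobalt | CC1=[N+](O)[Co-3]2(Cl)([n+]3ccccc3)([N+](O)=C1C)C(=O)C(C)=C(OC)C2=O | intermediate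
6 | 1-phenyl-1H-tetrazole-5-thiol | Sc1nnnn1-c1ccccc1 | starting material
7 | 1-bromopentane | CCCCCBr | starting material
8 | 5-(pentylsulfanyl)-1-phenyl-1H-tetrazole | CCCCCSc1nnnn1-c1ccccc1 | intermediate
9 | 5-(pentylsulfonyl)-1-phenyl-1H-tetrazole | CCCCCS(=O)(=O)c1nnnn1-c1ccccc1 | intermediate
10 | pentadecanolide (oxacyclohexadecan-2-one) | O=C1CCCCCCCCCCCCCCO1 | starting material
11 | methyl 15-hydroxypentadecanoate | COC(=O)CCCCCCCCCCCCCCO | intermediate
12 | methyl 15-oxopentadecanoate | COC(=O)CCCCCCCCCCCCCC=O | intermediate
13 | methyl (E)-icos-15-enoate | CCCC/C=C/CCCCCCCCCCCCCC(=O)OC | intermediate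
14 | lithium enolate of (E)-1,1-dibromohenicos-16-en-2-one | [Li]OC(=C(Br)Br)CCCCCCCCCCCCC/C=C/CCCC | intermediate
15 | lithium (E)-henicos-16-en-1-yn-1-olate | [Li]OC#CCCCCCCCCCCCCC/C=C/CCCC | intermediate
16 | (E)-(henicos-16-en-1-yn-1-yloxy)tri(propan-2-yl)silane | CC(C)[Si](OC#CCCCCCCCCCCCCC/C=C/CCCC)(C(C)C)C(C)C | intermediate
17 | seven-membered cobaltacycle: chloro(dimethylglyoxime)(pyridine)cobalt bound to the siloxy-bearing alkenyl carbon and to the acyl carbon next to C–CH3 | CC1=[N+](O)[Co-3]2(Cl)([n+]3ccccc3)([N+](O)=C1C)C(=O)C(C)=C(OC)C(=O)C(CCCCCCCCCCCCC/C=C/CCCC)=C2O[Si](C(C)C)(C(C)C)C(C)C | intermediate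
18 | 2-methoxy-3-methyl-6-[(E)-nonadec-14-en-1-yl]-5-[tri(propan-2-yl)silyloxy]cyclohexa-2,5-diene-1,4-dione | COC1=C(C)C(=O)C(O[Si](C(C)C)(C(C)C)C(C)C)=C(CCCCCCCCCCCCC/C=C/CCCC)C1=O | intermediate
19 | 2,5-dihydroxy-3-methyl-6-[(E)-nonadec-14-en-1-yl]cyclohexa-2,5-diene-1,4-dione | CCCC/C=C/CCCCCCCCCCCCCC1=C(O)C(=O)C(C)=C(O)C1=O | target

**Totals**
Total step count: 10.
Longest linear sequence: 6 steps (10 → 11 → 12 → 13 → 16 → 18 → 19).

**Steps most likely to fail**

1. Step 9. The alkyne may insert with the wrong orientation, so that the chain-bearing carbon bonds to the acyl carbon next to C–CH3, or the Lewis acid may ionise and oligomerise the siloxyalkyne before insertion.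
Fallback, setting out from 3 and 13 and coming back at 19: lithium ethoxyacetylide (ethoxyacetylene, n-BuLi, THF, −78 °C) should add to the more electrophilic carbonyl of 3 to give 4-(ethoxyethynyl)-4-hydroxy-3-methoxy-2-methylcyclobut-2-en-1-one F1. Thermolysis in p-xylene at reflux (Moore rearrangement through the alkynyl vinylketene) should give 5-ethoxy-2-methoxy-3-methylcyclohexa-2,5-diene-1,4-dione F2, which has one free ring position. Ester 13 is saponified (LiOH, THF/H2O) to (E)-icos-15-enoic acid F3. Silver-catalysed persulfate decarboxylation of F3 (AgNO3 cat., (NH4)2S2O8, MeCN/H2O, 65 °C) in the presence of F2 should add the C19 radical at the free position (Minisci-type radical alkylation of a quinone) to give 5-ethoxy-2-methoxy-3-methyl-6-[(E)-nonadec-14-en-1-yl]cyclohexa-2,5-diene-1,4-dione F4. Hydrolysis under the conditions of step 10 gives 19.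

2. Step 8. The carbenoid rearrangement to the ynolate may be incomplete, and the ynol silyl ether may be lost by protonation and hydrolysis during isolation.
Fallback, setting out from 13 and coming back at 16: reduction of 13 (i-Bu2AlH, CH2Cl2, −78 °C) gives (E)-icos-15-enal F5. Ohira–Bestmann homologation (dimethyl (1-diazo-2-oxopropyl)phosphonate, K2CO3, MeOH) gives (E)-henicos-16-en-1-yne F6. The lithium acetylide of F6 (n-BuLi, THF, −78 °C) is oxidised with t-BuOOLi to the same lithium ynolate 15, which i-Pr3SiCl silylates on oxygen to 16. The ynolate then arises by acetylide oxidation and not by a carbenoid shift.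

3. Step 7. The E selectivity of the sulfone addition may erode, leaving Z alkene that cannot be separated from the long-chain product, and the metalated sulfone may self-condense before the aldehyde is added.
Fallback, setting out from 12 and coming back at 13: Ohira–Bestmann homologation of 12 gives methyl hexadec-15-ynoate F7. Syn-hydrozirconation with Cp2Zr(H)Cl followed by I2 gives methyl (E)-16-iodohexadec-15-enoate F8 with the geometry fixed by the syn addition. Negishi coupling with n-BuZnBr and PdCl2(dppf) in THF proceeds with retention and gives 13.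

**Further compounds**
F1 | step 9 | 4-(ethoxyethynyl)-4-hydroxy-3-methoxy-2-methylcyclobut-2-en-1-one (racemic) | CCOC#CC1(O)C(OC)=C(C)C1=O
F2 | step 9 | 5-ethoxy-2-methoxy-3-methylcyclohexa-2,5-diene-1,4-dione | CCOC1=CC(=O)C(OC)=C(C)C1=O
F3 | step 9 | (E)-icos-15-enoic acid | CCCC/C=C/CCCCCCCCCCCCCC(=O)O
F4 | step 9 | 5-ethoxy-2-methoxy-3-methyl-6-[(E)-nonadec-14-en-1-yl]cyclohexa-2,5-diene-1,4-dione | CCOC1=C(CCCCCCCCCCCCC/C=C/CCCC)C(=O)C(OC)=C(C)C1=O
F5 | step 8 | (E)-icos-15-enal | CCCC/C=C/CCCCCCCCCCCCCC=O
F6 | step 8 | (E)-henicos-16-en-1-yne | CCCC/C=C/CCCCCCCCCCCCCC#C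
F7 | step 7 | methyl hexadec-15-ynoate | C#CCCCCCCCCCCCCCC(=O)OC
F8 | step 7 | methyl (E)-16-iodohexadec-15-enoate | I/C=C/CCCCCCCCCCCCCC(=O)OC
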